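**Strategy.** Ring A is disconnected at C3–C4 (drimane numbering). The gem-dimethyl carbon C4 and the six carbons of ring B (C5–C10) are traced back to the pinane skeleton of (1R,5R)-verbenone: its bridgehead becomes C5 and its CMe2 bridge is a masked tertiary C4 cation next to it. Conjugate allylation anti to that bridge sets C10; the allyl terminus is turned into a (Z)-vinylsilane and C9 is benzylated with the arene. In the key step TiCl4 fragments the cyclobutane and the liberated C4 cation is captured by the vinylsilane, so that the bicyclo[3.1.1]heptanone becomes the trans-decalone in one operation. Hydrogenation, C9 equilibration, methylenation and arene oxidation finish tauranin.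

Key step: step 7

Remark: (1R,5R)-(+)-verbenone is assumed to be purchased enantiopure (it is otherwise one allylic oxidation from (1R)-(+)-α-pinene). Atom numbers follow the drimane numbering of the target: ring A = C1–C5 and C10, ring B = C5–C10, C11 = benzylic CH2, C12 = exocyclic CH2.

**Route**

Step 1
Reactants: 1 2,4-dimethoxyphenol
Product: 2 tert-butyl(2,4-dimethoxyphenoxy)dimethylsilane
Conditions: TBSCl, imidazole, DMF, rt
Reagents that add atoms: tert-butyldimethylsilyl chloride, CC(C)(C)[Si](C)(C)Cl
Why: Routine silylation of a phenol; the bulky silyl ether is a poor directing group, which leaves the lithiation in step 2 to the two methoxy groups.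

Step 2
Reactants: 2 tert-butyl(2,4-dimethoxyphenoxy)dimethylsilane
Product: 4 [3-(tert-butyldimethylsilyloxy)-2,6-dimethoxyphenyl]methanol, via aryllithium 3 (not isolated)
Conditions: n-BuLi, THF, 0 °C; then (CH2O)n, 0 °C → rt; aq. NH4Cl
Reagents that add atoms: paraformaldehyde (as formaldehyde), C=O
Why: Directed ortho-metalation removes the proton flanked by both methoxy groups (the most acidic, doubly coordinated site), and the aryllithium adds to formaldehyde.

Step 3
Reactants: 4 [3-(tert-butyldimethylsilyloxy)-2,6-dimethoxyphenyl]methanol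
Product: 5 [3-(bromomethyl)-2,4-dimethoxyphenoxy](tert-butyl)dimethylsilane
Conditions: CBr4, PPh3, CH2Cl2, 0 °C; used at once
Reagents that add atoms: carbon tetrabromide, BrC(Br)(Br)Br
Why: Appel reaction under neutral conditions that spare the aryl silyl ether; the electron-rich benzylic bromide is used without purification.

Step 4
Reactants: 6 (1R,5R)-(+)-verbenone
Product: 8 (1R,4R,5R)-4,6,6-trimethyl-4-(prop-2-en-1-yl)bicyclo[3.1.1]heptan-2-one, via silyl enol ether 7 (not isolated)
Conditions: allylMgBr, CuBr·SMe2, LiCl, TMSCl, THF, −78 °C; then 1 M HCl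
Reagents that add atoms: allylmagnesium bromide, C=CC[Mg]Br
Why: Chlorotrimethylsilane-accelerated conjugate addition of an allylcopper reagent, which enters anti to the gem-dimethyl bridge, so that the new quaternary centre (C10) is set by the bridgehead that becomes C5 and the allyl group is trans to the CMe2 carbon (future C4) across the C5–C10 bond.

Step 5
Reactants: 8 (1R,4R,5R)-4-allyl-4,6,6-trimethylbicyclo[3.1.1]heptan-2-one
Product: 9 (1R,4R,5R)-4,6,6-trimethyl-4-[(2Z)-3-(triethylsilyl)prop-2-en-1-yl]bicyclo[3.1.1]heptan-2-one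
Conditions: Et3SiH, [Ir(OMe)(cod)]2 (cat.), 4,4'-di-tert-butyl-2,2'-bipyridine, norbornene, THF, 40 °C
Reagents that add atoms: triethylsilane, CC[SiH](CC)CC
Why: Iridium-catalysed dehydrogenative silylation of a terminal alkene with norbornene as hydrogen acceptor, a reaction that gives (Z)-vinylsilanes selectively and tolerates ketones.

Step 6
Reactants: 9 (Z)-vinylsilane ketone; 5 benzylic bromide
Product: 11 (1R,3S,4S,5S)-3-{[3-(tert-butyldimethylsilyloxy)-2,6-dimethoxyphenyl]methyl}-4,6,6-trimethyl-4-[(2Z)-3-(triethylsilyl)prop-2-en-1-yl]bicyclo[3.1.1]heptan-2-one, via lithium enolate 10 (not isolated)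
Conditions: LiN(iPr)2, THF, −78 °C; then 5, DMPU, −78 → 0 °C
Reagents that add atoms: none
Why: Ketone enolate alkylation (SN2): the bridgehead α-carbon cannot enolise (Bredt), so only the CH2 group (C9) is deprotonated, and the activated benzylic bromide should enter anti to the gem-dimethyl bridge, a C9 configuration that is corrected in step 8.

Step 7
Reactants: 11 benzylated bicyclic ketone
Product: 14 (1S,4aS,8aS)-1-{[3-(tert-butyldimethylsilyloxy)-2,6-dimethoxyphenyl]methyl}-5,5,8a-trimethyl-3,4,4a,5,8,8a-hexahydronaphthalen-2(1H)-one, via ring-opened C4 cation 12 (not isolated), via trichlorotitanium enolate 13 (not isolated)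
Conditions: TiCl4, CH2Cl2, −78 → 0 °C; then H2O
Reagents that add atoms: none
Why: Proposed new method: TiCl4 bound to the ketone should induce heterolysis of the strained cyclobutane bond between the α-carbon C7 and the CMe2 carbon C4 (driven by strain release and by formation of a tertiary cation and a titanium enolate), and the C4 cation is then captured at the silicon-bearing carbon C3 of the vinylsilane, after which chloride removes the silyl group from the β-silyl cation to leave the C2=C3 alkene. The closest known reaction types are the Lewis acid cleavage of the cyclobutane in nopinone-type ketones (there ended by acetate capture or proton loss) and the vinylsilane-terminated cation–olefin cyclization; their union in one flask is the new element. Ring A closes in the 6-endo-trig mode with respect to the vinylsilane through a chair-like transition state. No new stereocentre is formed: C5 and C10 enter with the C4 carbon and the C1 chain trans on ring B, so only the trans ring fusion can arise, and C9 is untouched. The step needs cleavage of the C4–C7 and not the C4–C5 bond, which is secured because only C7 is α to the activated carbonyl group, and ipso attack at C3, which is secured by β-silicon stabilisation of the C2 cation and by the (Z) geometry that lets the C–Si bond align with little motion. Proton loss from the cation to an isopropenyl group is reversible in this medium and should drain back into the cyclization.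

Step 8
Reactants: 14 9-epi octalone
Product: 16 (1R,4aS,8aS)-1-[(3-hydroxy-2,6-dimethoxyphenyl)methyl]-5,5,8a-trimethyloctahydronaphthalen-2(1H)-one, via saturated 9-epi ketone 15 (not isolated)
Conditions: H2 (1 atm), Pd/C, EtOAc, rt; filter; then NaOMe, MeOH, 50 °C; aq. NH4Cl
Reagents that add atoms: none
Why: Heterogeneous hydrogenation saturates the C2=C3 alkene, and methoxide then removes the aryl silyl group and equilibrates C9 through the enolate to the ketone with the equatorial arylmethyl group (9α-H, the natural configuration), which is expected to be the more stable epimer because it avoids the syn-axial hydrogens at C5 and C7.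

Step 9
Reactants: 16 phenolic decalone
Product: 17 2,4-dimethoxy-3-{[(1S,4aS,8aS)-5,5,8a-trimethyl-2-methylidenedecahydronaphthalen-1-yl]methyl}phenol
Conditions: Ph3PCH3Br, KOtBu (excess), toluene, 90 °C
Reagents that add atoms: methyltriphenylphosphonium bromide, C[P+](c1ccccc1)(c1ccccc1)c1ccccc1.[Br-]
Why: Wittig methylenation of the hindered C8 ketone with excess ylide (one equivalent is held back by the phenol); C9 should already have its thermodynamic configuration, so the basic medium should not erode it.

Step 10
Reactants: 17 exocyclic alkene phenol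
Product: 18 6-(hydroxymethyl)-2,4-dimethoxy-3-{[(1S,4aS,8aS)-5,5,8a-trimethyl-2-methylidenedecahydronaphthalen-1-yl]methyl}phenol
Conditions: 37% aq. HCHO, NaOH (0.5 equiv), THF/H2O, rt
Reagents that add atoms: formaldehyde, C=O
Why: Lederer–Manasse ortho-hydroxymethylation of the phenoxide, regiospecific because the other ortho position and the para position carry methoxy groups.

Step 11
Reactants: 18 salicyl alcohol
Product: 19 6-(hydroxymethyl)-2-methoxy-3-{[(1S,4aS,8aS)-5,5,8a-trimethyl-2-methylidenedecahydronaphthalen-1-yl]methyl}cyclohexa-2,5-diene-1,4-dione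
Conditions: (NH4)2Ce(NO3)6, MeCN/H2O, 0 °C
Reagents that add atoms: water, O
Why: Oxidative demethylation of a para-methoxyphenol to the 1,4-benzoquinone (single-electron oxidation, attack of water at the methoxy-bearing carbon, loss of methanol), under cold, brief conditions that should spare the primary alcohol and the isolated alkene.

Step 12
Reactants: 19 methoxyquinone
Product: 20 tauranin
Conditions: NaOH, THF/H2O, 0 °C → rt; then 1 M HCl
Reagents that add atoms: sodium hydroxide, [Na+].[OH-]
Why: Addition–elimination of hydroxide at the methoxy-bearing carbon of the vinylogous ester turns the 2-methoxyquinone into the 2-hydroxyquinone, which is protected as its delocalised anion until acidification.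

**Compound list**

1 | 2,4-dimethoxyphenol | COc1ccc(O)c(OC)c1 | starting material
2 | tert-butyl(2,4-dimethoxyphenoxy)dimethylsilane | COc1ccc(O[Si](C)(C)C(C)(C)C)c(OC)c1 | intermediate
3 | [3-(tert-butyldimethylsilyloxy)-2,6-dimethoxyphenyl]lithium | COc1ccc(O[Si](C)(C)C(C)(C)C)c(OC)c1[Li] | intermediate
4 | [3-(tert-butyldimethylsilyloxy)-2,6-dimethoxyphenyl]methanol | COc1ccc(O[Si](C)(C)C(C)(C)C)c(OC)c1CO | intermediate
5 | [3-(bromomethyl)-2,4-dimethoxyphenoxy](tert-butyl)dimethylsilane | COc1ccc(O[Si](C)(C)C(C)(C)C)c(OC)c1CBr | intermediate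
6 | (1R,5R)-(+)-verbenone, (1R,5R)-4,6,6-trimethylbicyclo[3.1.1]hept-3-en-2-one | CC1=CC(=O)[C@@H]2C[C@H]1C2(C)C | starting material
7 | trimethylsilyl enol ether of 8 (2-trimethylsilyloxy-bicyclo[3.1.1]hept-2-ene, configuration as in 8) | C=CC[C@]1(C)C=C(O[Si](C)(C)C)[C@@H]2C[C@H]1C2(C)C | intermediate
8 | (1R,4R,5R)-4,6,6-trimethyl-4-(prop-2-en-1-yl)bicyclo[3.1.1]heptan-2-one (allyl anti to the CMe2 bridge) | C=CC[C@]1(C)CC(=O)[C@@H]2C[C@H]1C2(C)C | intermediate
9 | (1R,4R,5R)-4,6,6-trimethyl-4-[(2Z)-3-(triethylsilyl)prop-2-en-1-yl]bicyclo[3.1.1]heptan-2-one | CC[Si](CC)(CC)/C=C\C[C@]1(C)CC(=O)[C@@H]2C[C@H]1C2(C)C | intermediate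
10 | lithium enolate of 9 | CC[Si](CC)(CC)/C=C\C[C@]1(C)C=C(O[Li])[C@@H]2C[C@H]1C2(C)C | intermediate
11 | (1R,3S,4S,5S)-3-{[3-(tert-butyldimethylsilyloxy)-2,6-dimethoxyphenyl]methyl}-4,6,6-trimethyl-4-[(2Z)-3-(triethylsilyl)prop-2-en-1-yl]bicyclo[3.1.1]heptan-2-one (arylmethyl group and side chain both anti to the CMe2 bridge) | CC[Si](CC)(CC)/C=C\C[C@]1(C)[C@H](Cc2c(OC)ccc(O[Si](C)(C)C(C)(C)C)c2OC)C(=O)[C@@H]2C[C@H]1C2(C)C | intermediate
12 | ring-opened zwitterion: tertiary C4 carbocation with tetrachlorotitanate enolate (cyclohexene ring B, C5 and C10 substituents trans) | CC[Si](CC)(CC)/C=C\C[C@]1(C)[C@H](Cc2c(OC)ccc(O[Si](C)(C)C(C)(C)C)c2OC)C(O[Ti-](Cl)(Cl)(Cl)Cl)=CC[C@H]1[C+](C)C | intermediate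
13 | trichlorotitanium enolate of 14 | Cl[Ti](Cl)(Cl)OC1=CC[C@H]2C(C)(C)C=CC[C@]2(C)[C@@H]1Cc1c(OC)ccc(O[Si](C)(C)C(C)(C)C)c1OC | intermediate
14 | (1S,4aS,8aS)-1-{[3-(tert-butyldimethylsilyloxy)-2,6-dimethoxyphenyl]methyl}-5,5,8a-trimethyl-3,4,4a,5,8,8a-hexahydronaphthalen-2(1H)-one (trans-fused, C2=C3 alkene in ring A, 9-epi: arylmethyl axial) | O=C1CC[C@H]2C(C)(C)C=CC[C@]2(C)[C@@H]1Cc1c(OC)ccc(O[Si](C)(C)C(C)(C)C)c1OC | intermediate
15 | (1S,4aS,8aS)-1-{[3-(tert-butyldimethylsilyloxy)-2,6-dimethoxyphenyl]methyl}-5,5,8a-trimethyloctahydronaphthalen-2(1H)-one (9-epi) | O=C1CC[C@H]2C(C)(C)CCC[C@]2(C)[C@@H]1Cc1c(OC)ccc(O[Si](C)(C)C(C)(C)C)c1OC | intermediate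
16 | (1R,4aS,8aS)-1-[(3-hydroxy-2,6-dimethoxyphenyl)methyl]-5,5,8a-trimethyloctahydronaphthalen-2(1H)-one (5α-H, 9α-H, 10β-methyl) | O=C1CC[C@H]2C(C)(C)CCC[C@]2(C)[C@H]1Cc1c(OC)ccc(O)c1OC | intermediate
17 | 2,4-dimethoxy-3-{[(1S,4aS,8aS)-5,5,8a-trimethyl-2-methylidenedecahydronaphthalen-1-yl]methyl}phenol | C=C1CC[C@H]2C(C)(C)CCC[C@]2(C)[C@H]1Cc1c(OC)ccc(O)c1OC | intermediate
18 | 6-(hydroxymethyl)-2,4-dimethoxy-3-{[(1S,4aS,8aS)-5,5,8a-trimethyl-2-methylidenedecahydronaphthalen-1-yl]methyl}phenol | C=C1CC[C@H]2C(C)(C)CCC[C@]2(C)[C@H]1Cc1c(OC)cc(CO)c(O)c1OC | intermediate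
19 | 6-(hydroxymethyl)-2-methoxy-3-{[(1S,4aS,8aS)-5,5,8a-trimethyl-2-methylidenedecahydronaphthalen-1-yl]methyl}cyclohexa-2,5-diene-1,4-dione | C=C1CC[C@H]2C(C)(C)CCC[C@]2(C)[C@H]1CC1=C(OC)C(=O)C(CO)=CC1=O | intermediate
20 | tauranin, 2-hydroxy-6-(hydroxymethyl)-3-{[(1S,4aS,8aS)-5,5,8a-trimethyl-2-methylidenedecahydronaphthalen-1-yl]methyl}cyclohexa-2,5-diene-1,4-dione | C=C1CC[C@H]2C(C)(C)CCC[C@]2(C)[C@H]1CC1=C(O)C(=O)C(CO)=CC1=O | target

**Step count.** Total: 12 steps. Longest linear sequence: 10 steps (steps 1–3, then 6–12); the verbenone branch is 9 steps (steps 4–12).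

**Steps most likely to fail**

1. Step 7 (key step). The vinylsilane may add to the TiCl4-bound carbonyl group before the cyclobutane ionises, the C4 cation may rearrange by a 1,2-hydride shift from C5, or the vinylsilane may be protodesilylated by adventitious acid. The fallback separates the two events with known reactions and keeps the carbonyl masked. Starting from 11, the cyclobutane is cleaved with BF3·OEt2, Zn(OAc)2 and Ac2O to the ring-opened isopropenyl enol acetate F1. CF3CO2H in CH2Cl2 at 0 °C then protonates the isopropenyl group, and the tertiary cation closes ring A on the vinylsilane to give the bicyclic enol acetate F2. MeLi (THF, −78 °C) and aqueous work-up release the ketone, so the route is rejoined at 14.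

2. Step 6. C-alkylation at an enolate carbon flanked by a quaternary centre may be slow, so that O-alkylation and decomposition of the labile bromide take over. In the fallback, 9 is converted with LiN(iPr)2 and TMSCl into the trimethylsilyl enol ether F3. F3 is then alkylated with 5 under ZnBr2 catalysis in CH2Cl2 (SN1-type alkylation of a silyl enol ether by the stabilised benzylic cation), which returns the route to 11.

3. Step 4. The allyl nucleophile may add 1,2 to the carbonyl group instead of adding to the hindered β-carbon. In the fallback, 6 is treated with allylMgBr alone (THF, −78 °C) to make the 1,2-adduct on purpose, the tertiary dienol F4 (allyl group anti to the CMe2 bridge). KH with 18-crown-6 in THF then induces an anionic oxy-Cope rearrangement that carries the allyl group suprafacially to the β-carbon, and protonation of the enolate returns the route to 8.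

**Further compounds**

F1 | step 7 | ring-opened isopropenyl enol acetate of 11 (2-arylmethyl-3-methyl-4-isopropenyl-3-[(2Z)-3-(triethylsilyl)prop-2-enyl]cyclohex-1-enyl acetate) | CC[Si](CC)(CC)/C=C\C[C@]1(C)[C@H](Cc2c(OC)ccc(O[Si](C)(C)C(C)(C)C)c2OC)C(OC(C)=O)=CC[C@H]1C(C)=C
F2 | step 7 | bicyclic enol acetate of 14 | CC(=O)OC1=CC[C@H]2C(C)(C)C=CC[C@]2(C)[C@@H]1Cc1c(OC)ccc(O[Si](C)(C)C(C)(C)C)c1OC
F3 | step 6 | trimethylsilyl enol ether of 9 | CC[Si](CC)(CC)/C=C\C[C@]1(C)C=C(O[Si](C)(C)C)[C@@H]2C[C@H]1C2(C)C
F4 | step 4 | (1R,5R)-4,6,6-trimethyl-2-(prop-2-en-1-yl)bicyclo[3.1.1]hept-3-en-2-ol (allyl anti to the CMe2 bridge) | CC1=C[C@](O)(CC=C)[C@@H]2C[C@H]1C2(C)C
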